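**Retrosynthetic overview**
- The aldehyde is put on last, by Vilsmeier–Haack formylation at C5 of 21-(1H-pyrrol-2-yl)henicosanenitrile.
- The pyrrole, the only ring, is closed one step earlier by Paal–Knorr condensation of 22,25-dioxopentacosanenitrile with ammonia.
- The 1,4-dicarbonyl compound comes from a homoallylic alcohol (hydroboration, then double oxidation). The key C22–C23 bond is made by carbonyl allylation of 22-oxodocosanenitrile with allylboronic acid pinacol ester.
- The cyano-aldehyde comes from docosanedioic acid: half ester, acid to amide to nitrile, ester to alcohol to aldehyde.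

Assumption: the target is read as 21-(5-formyl-1H-pyrrol-2-yl)henicosanenitrile, C26H44N2O (nitrile carbon, twenty CH2 groups, then C2 of the pyrrole); it has no stereocentre, so there is no enantiomer to select, and the one stereocentre met on the way (C22 after the allylation) is made racemic and removed by oxidation.

**Route**

Step 1
Reactants: 1 docosanedioic acid
Product: 2 dimethyl docosanedioate
Conditions: MeOH (solvent), H2SO4 (cat.), reflux, 16 h
Reagents that add atoms: methanol, CO
Why: Fischer esterification in a large excess of methanol drives both carboxyl groups to the methyl ester, which crystallises on cooling.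

Step 2
Reactants: 2 dimethyl docosanedioate
Product: 4 22-methoxy-22-oxodocosanoic acid (monomethyl docosanedioate), via barium half-ester salt 3 (not isolated)
Conditions: Ba(OH)2·8H2O (0.5 equiv), MeOH/THF, 40 °C → rt; then 2 M HCl
Reagents that add atoms: barium hydroxide, [Ba+2].[OH-].[OH-] (hydroxide oxygen of the new carboxyl group)
Why: Partial saponification with half an equivalent of Ba(OH)2 stops largely at the half ester because its barium salt precipitates as it forms, and unreacted diester is recovered and recycled.

Step 3
Reactants: 4 22-methoxy-22-oxodocosanoic acid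
Product: 6 methyl 22-amino-22-oxodocosanoate, via acid chloride 5 (not isolated)
Conditions: (COCl)2, DMF (cat.), CH2Cl2, 0 °C → rt; volatiles removed; then NH3 (0.5 M in 1,4-dioxane), THF, 0 °C
Reagents that add atoms: ammonia, N; oxalyl chloride, O=C(Cl)C(=O)Cl (chlorine of intermediate 5 only)
Why: Acyl chloride formation followed by ammonolysis is the standard way to a primary amide, and the methyl ester is untouched at 0 °C.

Step 4
Reactants: 6 methyl 22-amino-22-oxodocosanoate
Product: 7 methyl 21-cyanohenicosanoate
Conditions: TFAA, pyridine, THF, 0 °C → rt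
Reagents that add atoms: none
Why: Dehydration of a primary amide with trifluoroacetic anhydride and pyridine is a mild, general nitrile synthesis that leaves the ester alone.

Step 5
Reactants: 7 methyl 21-cyanohenicosanoate
Product: 8 22-hydroxydocosanenitrile
Conditions: LiBH4, THF, 0 °C → 40 °C; then 1 M HCl, 0 °C
Reagents that add atoms: none
Why: LiBH4 is a chemoselective hydride that reduces esters to primary alcohols but does not attack aliphatic nitriles under these conditions.

Step 6
Reactants: 8 22-hydroxydocosanenitrile
Product: 9 22-oxodocosanenitrile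
Conditions: DMP, CH2Cl2, rt
Reagents that add atoms: none
Why: Dess–Martin oxidation takes the primary alcohol to the aldehyde at room temperature without over-oxidation and without touching the nitrile.

Step 7
Reactants: 9 22-oxodocosanenitrile; 10 allylboronic acid pinacol ester (2-allyl-4,4,5,5-tetramethyl-1,3,2-dioxaborolane)
Product: 12 22-hydroxypentacos-24-enenitrile (racemic), via pinacol borate ester 11 (not isolated)
Conditions: 10 (1.5 equiv), toluene, 60 °C, 16 h; then H2O, rt
Reagents that add atoms: allylboronic acid pinacol ester (compound 10), C=CCB1OC(C)(C)C(C)(C)O1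
Why: Carbonyl allylation by allylboration through a closed six-membered transition state is clean for aliphatic aldehydes and inert toward nitriles, and the new C22 carbinol centre is deliberately formed racemic because it becomes a ketone in step 9.

Step 8
Reactants: 12 22-hydroxypentacos-24-enenitrile
Product: 14 22,25-dihydroxypentacosanenitrile (racemic), via bis-9-BBN adduct 13 (not isolated)
Conditions: 9-BBN (2.5 equiv), THF, 0 °C → rt; then NaOAc (aq.), 30% H2O2, 0 °C → rt
Reagents that add atoms: hydrogen peroxide, OO (oxygen of the C25 hydroxyl); 9-BBN, B1C2CCCC1CCC2 (boron groups of intermediate 13 only)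
Why: Anti-Markovnikov hydroboration–oxidation with the bulky, alkene-selective 9-BBN puts the hydroxyl on the terminal carbon, the buffered peroxide work-up avoids nitrile hydration, and the C22 centre is untouched and stays racemic.

Step 9
Reactants: 14 22,25-dihydroxypentacosanenitrile
Product: 15 22,25-dioxopentacosanenitrile
Conditions: DMP (3 equiv), CH2Cl2, 0 °C → rt; crude product used at once
Reagents that add atoms: none
Why: In a double Dess–Martin oxidation the excess periodinane binds and oxidises both hydroxyls quickly, so the 1,4-diol goes to the 4-oxoaldehyde instead of a lactol or lactone, and the only stereocentre is removed.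

Step 10
Reactants: 15 22,25-dioxopentacosanenitrile
Product: 16 21-(1H-pyrrol-2-yl)henicosanenitrile
Conditions: NH4OAc (10 equiv), MeOH/THF, 50 °C, N2
Reagents that add atoms: ammonium acetate, CC(=O)[O-].[NH4+] (nitrogen)
Why: In the Paal–Knorr pyrrole synthesis ammonia condenses with both carbonyls of the 1,4-dicarbonyl compound and two dehydrations give the aromatic 2-substituted pyrrole under nearly neutral conditions that spare the nitrile.

Step 11
Reactants: 16 21-(1H-pyrrol-2-yl)henicosanenitrile
Product: 18 21-(5-formyl-1H-pyrrol-2-yl)henicosanenitrile (target), via iminium chloride 17 (not isolated)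
Conditions: POCl3, DMF, ClCH2CH2Cl, 0 °C → rt; then NaOAc (aq.), 70 °C
Reagents that add atoms: N,N-dimethylformamide, CN(C)C=O (formyl carbon); water, O (formyl oxygen); phosphoryl chloride, O=P(Cl)(Cl)Cl (chloride counter-ion of intermediate 17 only)
Why: Vilsmeier–Haack formylation attacks the free alpha position (C5) of the electron-rich 2-alkylpyrrole with high selectivity, and hydrolysis of the iminium salt releases the aldehyde.

**Compound list**

1 | docosanedioic acid | OC(=O)CCCCCCCCCCCCCCCCCCCCC(=O)O | starting material
2 | dimethyl docosanedioate | COC(=O)CCCCCCCCCCCCCCCCCCCCC(=O)OC | intermediate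
3 | barium bis(22-methoxy-22-oxodocosanoate) | COC(=O)CCCCCCCCCCCCCCCCCCCCC(=O)[O-].COC(=O)CCCCCCCCCCCCCCCCCCCCC(=O)[O-].[Ba+2] | intermediate
4 | 22-methoxy-22-oxodocosanoic acid | COC(=O)CCCCCCCCCCCCCCCCCCCCC(=O)O | intermediate
5 | methyl 22-chloro-22-oxodocosanoate | COC(=O)CCCCCCCCCCCCCCCCCCCCC(=O)Cl | intermediate
6 | methyl 22-amino-22-oxodocosanoate | COC(=O)CCCCCCCCCCCCCCCCCCCCC(N)=O | intermediate
7 | methyl 21-cyanohenicosanoate | COC(=O)CCCCCCCCCCCCCCCCCCCCC#N | intermediate
8 | 22-hydroxydocosanenitrile | N#CCCCCCCCCCCCCCCCCCCCCCO | intermediate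
9 | 22-oxodocosanenitrile | N#CCCCCCCCCCCCCCCCCCCCCC=O | intermediate
10 | allylboronic acid pinacol ester (2-allyl-4,4,5,5-tetramethyl-1,3,2-dioxaborolane) | C=CCB1OC(C)(C)C(C)(C)O1 | starting material
11 | 22-[(4,4,5,5-tetramethyl-1,3,2-dioxaborolan-2-yl)oxy]pentacos-24-enenitrile (racemic) | N#CCCCCCCCCCCCCCCCCCCCCC(CC=C)OB1OC(C)(C)C(C)(C)O1 | intermediate
12 | 22-hydroxypentacos-24-enenitrile (racemic) | N#CCCCCCCCCCCCCCCCCCCCCC(O)CC=C | intermediate
13 | 25-(9-borabicyclo[3.3.1]nonan-9-yl)-22-[(9-borabicyclo[3.3.1]nonan-9-yl)oxy]pentacosanenitrile (racemic) | N#CCCCCCCCCCCCCCCCCCCCCC(OB1C2CCCC1CCC2)CCCB1C2CCCC1CCC2 | intermediate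
14 | 22,25-dihydroxypentacosanenitrile (racemic) | N#CCCCCCCCCCCCCCCCCCCCCC(O)CCCO | intermediate
15 | 22,25-dioxopentacosanenitrile | N#CCCCCCCCCCCCCCCCCCCCCC(=O)CCC=O | intermediate
16 | 21-(1H-pyrrol-2-yl)henicosanenitrile | N#CCCCCCCCCCCCCCCCCCCCCc1ccc[nH]1 | intermediate
17 | N-{[5-(20-cyanoicosyl)-1H-pyrrol-2-yl]methylidene}-N-methylmethanaminium chloride | N#CCCCCCCCCCCCCCCCCCCCCc1ccc(C=[N+](C)C)[nH]1.[Cl-] | intermediate
18 | 21-(5-formyl-1H-pyrrol-2-yl)henicosanenitrile (5-(20-cyanoicosyl)-1H-pyrrole-2-carbaldehyde; no stereocentre) | N#CCCCCCCCCCCCCCCCCCCCCc1ccc(C=O)[nH]1 | target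

**Totals and risks**

Total step count: 11. Longest linear sequence: 11 steps (1 to 18; 10 is bought).

Steps most likely to fail:

Step 2, the statistical monohydrolysis, which gives only about half of the material per pass and needs recycling. The fallback sets out from diester 2 and comes back to the route at aldehyde 9. Ammonolysis of both ester groups (NH3 in MeOH, NaOMe cat., sealed vessel, 100 °C) gives docosanediamide F1. Double dehydration (TFAA, pyridine, 1,4-dioxane, 60 °C) gives docosanedinitrile F2. Half-reduction with i-Bu2AlH (1.0 equiv, toluene, −40 °C; then aq. HCl) gives 9, which separates easily on silica from unchanged F2 (recycled) and from the dialdehyde. The desymmetrisation is then a partial nitrile reduction instead of a partial saponification, and steps 2 to 6 are bypassed.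

Step 9, the double oxidation of the 1,4-diol, where a lactol could form and go on to the lactone, and where the keto-aldehyde is sensitive. The fallback sets out from diol 14 and comes back at 15, oxidising the two positions one after the other. Selective silylation of the primary hydroxyl (TBSCl, imidazole, CH2Cl2, 0 °C) gives 25-[(tert-butyldimethylsilyl)oxy]-22-hydroxypentacosanenitrile F3. Oxidation of the secondary alcohol (DMP) gives 25-[(tert-butyldimethylsilyl)oxy]-22-oxopentacosanenitrile F4. Removal of the silyl group (aq. HCl, THF) gives 25-hydroxy-22-oxopentacosanenitrile F5. Oxidation of the primary alcohol (DMP) gives 15. With the ketone already in place, the ring form of F5 is a hemiketal that cannot be oxidised to a lactone.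

Step 10, the Paal–Knorr closure with ammonia, whose product, a pyrrole with a free alpha position and free N–H, is prone to acid- and air-induced oligomerisation. The fallback sets out from 15 and comes back at 16. The condensation is run with p-toluenesulfonamide (TsNH2, p-TsOH cat., toluene, reflux, water separator) to give the acid-stable 21-[1-(4-methylbenzenesulfonyl)-1H-pyrrol-2-yl]henicosanenitrile F6, which can be purified and stored. The sulfonyl group is then removed (KOH, MeOH/THF/H2O, 40 °C) to release 16 under basic conditions, and 16 is taken straight into step 11.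

**Further compounds**

F1 | step 2 | docosanediamide | NC(=O)CCCCCCCCCCCCCCCCCCCCC(N)=O
F2 | step 2 | docosanedinitrile | N#CCCCCCCCCCCCCCCCCCCCCC#N
F3 | step 9 | 25-[(tert-butyldimethylsilyl)oxy]-22-hydroxypentacosanenitrile (racemic) | N#CCCCCCCCCCCCCCCCCCCCCC(O)CCCO[Si](C)(C)C(C)(C)C
F4 | step 9 | 25-[(tert-butyldimethylsilyl)oxy]-22-oxopentacosanenitrile | N#CCCCCCCCCCCCCCCCCCCCCC(=O)CCCO[Si](C)(C)C(C)(C)C
F5 | step 9 | 25-hydroxy-22-oxopentacosanenitrile | N#CCCCCCCCCCCCCCCCCCCCCC(=O)CCCO
F6 | step 10 | 21-[1-(4-methylbenzenesulfonyl)-1H-pyrrol-2-yl]henicosanenitrile | N#CCCCCCCCCCCCCCCCCCCCCc1cccn1S(=O)(=O)c1ccc(C)cc1
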